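At late times in the zeta run the monomer in chains stands near 32%, after 31% at 2.00 min, and the length asked for is such an amount divided by the number of chains begun.

| flask | free monomer | protic impurity | initiator | stray impurity | remark | time |
|---|---|---|---|---|---|---|
| zeta | 2.3 M | 0.23 M | 2 mol% | 14 mM | run made earlier |  |
| eta | 2.3 M | 0.23 M | 2 mol% | 44 mM | run made earlier |  |
| alder | 2.3 M | 0.230 M | 2 mol% | 16 mM |  | 4.0 min |
| maple | 2.3 M | 0.230 M | 2 mol% | 50 mM |  | 4.0 min |

- zeta (time / min: monomer in chains / %, free monomer / %): 0.333: 8, 89; 1.00: 22, 74; 2.00: 31, 64; 3.00: 32, 57
- eta (time / min: monomer in chains / %, free monomer / %): 0.250: 0, 98; 0.500: 1, 93; 1.33: 6, 88; 3.00: 14, 77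

(standard deviation of a reading: 1.5 percentage points)

- which of the two ends with the longer chains by the average number of monomer units in a chain (chains begun, living or dead) ("neither" if they lie within 10%) (alder / maple / neither)
- average number of monomer units in a chain (chains begun, living or dead) at the end, alder
- average number of monomer units in a chain (chains begun, living or dead) at the end, maple

- the average divides the monomer in chains by the number of chains begun, living and dead together
- the analysis behind the earlier runs scatters by 1.5 percentage points, standard deviation
- the earlier runs do not show the number of chains; that part of a forecast is a guess

My first pass for alder takes initiator and stray impurity as destroying each other one for one, which leaves the chain count n, initiator charged minus stray impurity, 0.0300 M. Zeta's last reading of monomer in chains over n then gives 24.5 units. For maple the same subtraction gives −0.00400 M, a negative count, so I go round again on eta. Its subtraction gives 0.00200 M, but comparing its late slope with zeta's early slope, at equal growth per chain, gives 0.00730 M. Continuing eta's slope to 4.0 min and dividing by this reading gives 59.2 units. I carry this length to maple, assuming that monomer in chains grows in proportion to the count, and so expect maple to be longer than alder.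

The forecast says maple, with 26 (15 to 42) for alder and 80 (20 to 300) for maple, where “only competitive escape starts chains, perhaps 3 mM”. Its maple value is higher than mine.

The flask gives maple, with 26.7 for alder and 54.7 for maple.

    free monomer + initiator → living end + monomer in chains (k = 0.170 /M/s)
    free monomer + living end → monomer in chains + living end, rate k2*[living end]*[free monomer] (k = 0.310 /M/s)
    monomer in chains + living end → free monomer + living end, rate k3*[living end] as long as [monomer in chains] is above zero (k = 0.380 /s)
    initiator + stray impurity → spent initiator (k = 100 /M/s)
    protic impurity + free monomer → quenched substrate (k = 0.00630 /M/s)

In alder the living end stands at 0.0300 M, which is n, and 34.8% of monomer in chains over n gives 26.7 units. Maple's chains are longer due to the difference in stray impurity: its living end is 0.00620 M. The poisoning step is only a part of maple's length: with that step taken away, the length in maple falls to 18.7. The neighbour flask, alder with 0.92 M of protic impurity, keeps n at 0.0300 M, so its 15.3% of monomer in chains gives 11.7 units; computed, it reaches 11.7.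

The earlier runs and the new flask were computed for an exercise, noise included.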